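Oak is charged as larch is, so you can read its first 20 h off larch, and the work lies in the remaining 60.0 h.

| flask | Sbt | Ctl | time |
|---|---|---|---|
| larch | 100 mM | 5.00 mM |  |
| alder | 150 mM | 5.00 mM |  |
| maple | 100 mM | 15.0 mM |  |
| oak | 100 mM | 5.00 mM | 80 h |

| larch run: time / h | larch run: [Sbt] / mM | alder run: time / h | alder run: [Sbt] / mM | maple run: time / h | maple run: [Sbt] / mM |
|---|---|---|---|---|---|
| 0.80 | 92.5 | 0.80 | 142.1 | 0.80 | 82.7 |
| 1.3 | 89.4 | 1.3 | 137.2 | 1.3 | 72.9 |
| 2.0 | 85.7 | 2.0 | 133.3 | 2.0 | 60.6 |
| 3.2 | 77.7 | 3.2 | 123.7 | 3.2 | 45.8 |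
| 5.0 | 69.4 | 5.0 | 115.3 | 5.0 | 27.6 |
| 8.0 | 60.7 | 8.0 | 103.6 | 8.0 | 12.5 |
| 13 | 51.0 | 13 | 92.3 | 13 | 3.0 |
| 20 | 44.1 | 20 | 80.1 | 20 | 0.5 |

(scatter of a reading: 0.5 mM)

- Overall: Sbt -> Pdt, with Ctl as catalyst.
- Constant volume, constant temperature.
- What is held in complexes is read along with the free species.
- An order is taken over about fifteen percent of the charge, up and down.

* order of the initial rate in [Sbt], near the charge of the larch run, the rate being that where two percent of its Sbt are Pdt (one fixed amount of Pdt, the same in the runs compared)
* order of the initial rate in [Ctl], near the charge of the larch run, the rate being that where two percent of its Sbt are Pdt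
* Sbt in the oak run at 80 h, as a share of the Sbt charged

Follow one Sbt molecule. A rate constant is its chance per hour of taking an exit, and you can test for two exits: through Ctl, or by a first-order side reaction that ignores Ctl. Over the first 2.0 h, larch loses 7.15 mM h⁻¹ and alder 8.35 mM h⁻¹. That ratio of 1.17 is smaller than the charge ratio of 1.50, so the exit through Ctl responds weakly to Sbt.

So take the catalysed rate as equal in larch and alder from 8.0 h to 20 h. There larch loses 1.38 mM h⁻¹ around 52.4 mM, and alder loses 1.96 mM h⁻¹ around 91.8 mM. The rate difference over the Sbt difference reads 0.0146 h⁻¹: this is k, the leak constant, the chance per hour that a Sbt molecule leaves without Ctl.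

Subtract k times Sbt from larch's late rate and 0.620 mM h⁻¹ remains for Ctl, far less than larch's early total, so the catalysed exit is fading there. Subtract the leak from the early rates as well, and the orders read about 0.200 in Sbt and 1.06 in Ctl, readings taken over wider spans than those asked. For oak, start from larch's 44.1 mM and let k act to 80 h: that leaves 18.4% of the charge. The fading catalysed rate takes a little more, so you commit to just under that.

The forecast gave 0.3, 0.96 and 36%, on the ground that “The catalyst must be dying with time.” The flask gives 0.16, 1.0 and 16.3%.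

    Ctl + Sbt ⇌ Ctl.Sbt, settled at all times (60.40 M⁻¹)
    Ctl.Sbt → Pdt + Ctl (1.825 h⁻¹)
    Ctl.Sbt → X + Sbt (0.2362 h⁻¹)
    Sbt → J (0.01588 h⁻¹)

The step from Sbt to J is the main reason for oak's low figure: with that step taken away, oak holds 61.4% at 80 h, against 16.3% as it stands. Your k applied to that 61.4% gives 19.1%. Alder's Sbt readings already went into k, so the new evidence here is its Pdt time. At 17.3 h, a straight line between its last two readings has 65.2 mM of Sbt gone, while Pdt stands at 37.5 mM, so 27.7 mM left by the other exit. k times that time times alder's mean Sbt gives 29.6 mM.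

The data were computed with made-up constants; scatter was added.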